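The six-membered carbocycle of the target carries the amide N on C2 and the oxirane O on C5, in a 1,4-relationship (ketone at C1, tertiary carbinol at C4, oxirane spanning C5 and C6). This pattern is disconnected by an acylnitroso hetero-Diels–Alder reaction. In one operation the whole 5-cyclohexylpentadienoyl chain is bonded through N to C2. Oxygen is bonded to C5 on the face of the C4 oxygen. C1 is left as a silyl enol ether whose C6 terminus can be halogenated for oxirane closure. The precursor is an enantiopure 4-silyloxy-4-alkenylcyclohexa-1,5-dienyl silyl ether (diene C2=C1–C6=C5), obtained by desymmetrising a p-quinol.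

Key step: step 8

Remark (numbering): target numbering is used for all ring compounds: C1 ketone, C2 (N), C3, C4 (carbinol), C5/C6 (oxirane), lower chain C7–C13.
Remark (descriptors): C4 keeps one spatial arrangement from 8 to 33. Its CIP label is S in 8, 9 and 16–21 and R from 22 on, only because C3 outranks C7 once C2=C3 is present.
Assumption: the sense of induction of the Ph-BPE–CuH catalyst on 7 cannot be read from the structure. Both ligand antipodes are commercial, and the route is written for the one that delivers the S-enone in a test run.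

Step 1
Reactants: 1 prop-2-yn-1-ol
Product: 2 (E)-3-(tributylstannyl)prop-2-en-1-ol
Conditions: Bu3SnH, AIBN (cat.), neat, 80 °C; chromatography
Reagents that add atoms: tributyltin hydride, CCCC[SnH](CCCC)CCCC
Why: Radical hydrostannation of a terminal alkyne puts tin on the terminal carbon, and reversible stannyl-radical addition equilibrates the adduct to the E-vinylstannane, which is separated from the minor isomers.

Step 2
Reactants: 2 (E)-3-(tributylstannyl)prop-2-en-1-ol; 3 4,4-dimethoxycyclohexa-2,5-dien-1-one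
Product: 6 4-hydroxy-4-[(E)-3-hydroxyprop-1-en-1-yl]cyclohexa-2,5-dien-1-one, via dilithio reagent 4 (not isolated), via dimethyl ketal adduct 5 (not isolated)
Conditions: n-BuLi (2.1 equiv), THF, −78 → −20 °C; 3, −78 °C; then AcOH–H2O–THF, rt
Reagents that add atoms: water, O
Why: Tin–lithium exchange retains the E geometry, the vinyllithium adds 1,2 to the only carbonyl of the quinone monoketal, and the doubly allylic ketal hydrolyses under acid too weak for a dienone–phenol shift, so the p-quinol is built without oxidising an alkenylphenol whose side chain would compete.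

Step 3
Reactants: 6 4-hydroxy-4-[(E)-3-hydroxyprop-1-en-1-yl]cyclohexa-2,5-dien-1-one
Product: 7 4-(triethylsilyloxy)-4-[(E)-3-(triethylsilyloxy)prop-1-en-1-yl]cyclohexa-2,5-dien-1-one
Conditions: TESOTf (2.4 equiv), 2,6-lutidine (3 equiv), CH2Cl2, −78 → 0 °C
Reagents that add atoms: triethylsilyl triflate, CC[Si](CC)(CC)OS(=O)(=O)C(F)(F)F
Why: Silyl triflate/lutidine silylation covers the tertiary and the primary hydroxyl alike, and the same group at two sterically very different sites allows the C9 ether to be released first and the robust C4 ether last.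

Step 4
Reactants: 7 4-(triethylsilyloxy)-4-[(E)-3-(triethylsilyloxy)prop-1-en-1-yl]cyclohexa-2,5-dien-1-one
Product: 8 (S)-4-(triethylsilyloxy)-4-[(E)-3-(triethylsilyloxy)prop-1-en-1-yl]cyclohex-2-en-1-one (remaining C=C is C5=C6)
Conditions: Cu(OAc)2·H2O (5 mol %), Ph-BPE (5.5 mol %, enantiomer that gives the S-enone), (EtO)2MeSiH (1.1 equiv), t-BuOH (1.1 equiv), toluene, −20 °C
Reagents that add atoms: none
Why: CuH-catalysed asymmetric conjugate reduction, known as a desymmetrisation of 4,4-disubstituted cyclohexa-2,5-dienones, lets the chiral bisphosphine–CuH complex choose one of the two enantiotopic enone units and deliver hydride to C3 only, which makes C4 stereogenic (S), while any over-reduction should mainly remove the minor enantiomer.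

Step 5
Reactants: 8 (S)-4-(triethylsilyloxy)-4-[(E)-3-(triethylsilyloxy)prop-1-en-1-yl]cyclohex-2-en-1-one
Product: 9 tert-butyl(dimethyl){[(4S)-4-(triethylsilyloxy)-4-[(E)-3-(triethylsilyloxy)prop-1-en-1-yl]cyclohexa-1,5-dien-1-yl]oxy}silane
Conditions: TBSOTf (1.2 equiv), Et3N (2.5 equiv), CH2Cl2, −78 → 0 °C; NaHCO3 work-up, Et3N-deactivated silica
Reagents that add atoms: tert-butyldimethylsilyl triflate, CC(C)(C)[Si](C)(C)OS(=O)(=O)C(F)(F)F
Why: Soft enolisation can only remove a C2 proton because the γ-position C4 is quaternary, so the cross-conjugated 2-silyloxy-1,3-diene is the sole enol ether possible, and the constantly basic medium suppresses aromatisation by loss of silanol.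

Step 6
Reactants: 10 cyclohexanecarboxaldehyde; 11 triethyl 4-phosphonocrotonate
Product: 13 ethyl (2E,4E)-5-cyclohexylpenta-2,4-dienoate, via lithiated phosphonate 12 (not isolated)
Conditions: LiHMDS, THF, −78 °C; 10, −78 °C → rt
Reagents that add atoms: none
Why: The vinylogous Horner–Wadsworth–Emmons reaction of the stabilised allylic phosphonate anion is E-selective for the new alkene and keeps the existing E-alkene.

Step 7
Reactants: 13 ethyl (2E,4E)-5-cyclohexylpenta-2,4-dienoate
Product: 14 (2E,4E)-5-cyclohexyl-N-hydroxypenta-2,4-dienamide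
Conditions: NH2OH·HCl, KOH, MeOH, 0 °C → rt; acidify to pH 5
Reagents that add atoms: hydroxylamine hydrochloride, NO.Cl
Why: Direct hydroxylaminolysis of conjugated esters under alkaline methanolic conditions is the routine entry to unsaturated hydroxamic acids, acyl substitution being faster than conjugate addition.

Step 8
Reactants: 9 tert-butyl(dimethyl){[(4S)-4-(triethylsilyloxy)-4-[(E)-3-(triethylsilyloxy)prop-1-en-1-yl]cyclohexa-1,5-dien-1-yl]oxy}silane; 14 (2E,4E)-5-cyclohexyl-N-hydroxypenta-2,4-dienamide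
Product: 16 (1S,4S,7S)-3-[(2E,4E)-5-cyclohexylpenta-2,4-dienoyl]-5-(tert-butyldimethylsilyloxy)-7-(triethylsilyloxy)-7-[(E)-3-(triethylsilyloxy)prop-1-en-1-yl]-2-oxa-3-azabicyclo[2.2.2]oct-5-ene, via acylnitroso compound 15 (not isolated)
Conditions: n-Bu4NIO4 (1.5 equiv), CH2Cl2, −20 °C; 14 (1.5 equiv) in CH2Cl2–DMF added over 2 h
Reagents that add atoms: none
Why: Periodate oxidises 14 to acylnitroso compound 15, which is intercepted at once by the ring-locked s-cis diene C2=C1–C6=C5 of 9 in a concerted, asynchronous [4+2] cycloaddition in which C2–N bonding runs ahead of C5–O bonding; the reaction type is the acylnitroso hetero-Diels–Alder reaction, established for cyclohexa-1,3-dienes and their 2-silyloxy derivatives. The one new ring, the six-membered 1,2-oxazine C2–N–O–C5–C6–C1, closes by suprafacial cycloaddition through a boat-like transition state and bridges the carbocycle to a 2-oxa-3-azabicyclo[2.2.2]octene. Regiocontrol is needed and is doubly secured: the donor oxygen on C1 puts the largest HOMO coefficient on C2, which pairs with nitrogen as the more electrophilic end of N=O, and the bulky acylated nitrogen thereby stays remote from quaternary C4. C2 and C5 are created together on one face, so both are controlled by the C4 stereocentre: entry syn to the C4–O bond and anti to the larger alkenyl group is the usual course for 5-oxy-5-carbon-substituted cyclohexa-1,3-dienes, and here the atom that must pass C4 is the bare nitroso oxygen. Chemoselectivity is secured because the dienoyl tails of 14 and 15 are acceptor-substituted and s-trans and the C7=C8 alkene is isolated, while slow addition keeps 15 dilute. If a stepwise nitroso-aldol pathway intervened, collapse of the N–O oxygen onto C5 would give the same bicycle.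

Step 9
Reactants: 16 bicyclic oxazine
Product: 17 (2E,4E)-N-[(1S,4S,5S)-2-(tert-butyldimethylsilyloxy)-4-hydroxy-5-(triethylsilyloxy)-5-[(E)-3-(triethylsilyloxy)prop-1-en-1-yl]cyclohex-2-en-1-yl]-5-cyclohexylpenta-2,4-dienamide (N on C2, O on C4 and OH on C5 all cis)
Conditions: SmI2 (2.5 equiv), THF, −78 → −20 °C; pH 7 buffer; used without delay
Reagents that add atoms: none
Why: Reductive N–O cleavage of an N-acyl-1,2-oxazine by two single-electron transfers is fast below 0 °C, outruns reduction of a dienamide when no proton donor or HMPA is present, touches no stereocentre, and in an aprotic medium leaves the silyl enol ether intact.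

Step 10
Reactants: 17 amido alcohol
Product: 19 (2S,4S,5S,6R)-2-[(2E,4E)-5-cyclohexylpenta-2,4-dienoylamino]-5,6-epoxy-4-(triethylsilyloxy)-4-[(E)-3-(triethylsilyloxy)prop-1-en-1-yl]cyclohexan-1-one, via bromo ketone 18 (not isolated)
Conditions: NBS (1.05 equiv), THF, −78 °C; then DBU (1.5 equiv), −78 → 0 °C
Reagents that add atoms: none
Why: Electrophilic α-bromination of the silyl enol ether should occur at C6 on the face opposite the three cis heteroatoms on C2, C4 and C5, and base-induced bromohydrin closure (3-exo-tet SN2 with inversion at C6) then fixes C6 as R with the oxirane oxygen syn to the C4 oxygen, a cis-bromide being able to epimerise through the enol and drain into the same epoxide.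

Step 11
Reactants: 19 epoxy amido ketone
Product: 22 (4R,5S,6R)-2-[(2E,4E)-5-cyclohexylpenta-2,4-dienoylamino]-5,6-epoxy-4-(triethylsilyloxy)-4-[(E)-3-(triethylsilyloxy)prop-1-en-1-yl]cyclohex-2-en-1-one, via N-chloro amide 20 (not isolated), via N-acylimine 21 (not isolated)
Conditions: t-BuOCl (1.1 equiv), CH2Cl2, −40 → 0 °C, dark; then DBU (1.5 equiv), 0 °C
Reagents that add atoms: none
Why: N-Chlorination–dehydrochlorination, the sequence used for dehydroamino acids, removes HCl across N–C2 to an N-acylimine that tautomerises to the hydrogen-bonded, ketone-conjugated enamide, and any chlorination at C2 through the enol would lose HCl to the same product.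

Step 12
Reactants: 22 bis-TES enamide
Product: 23 (4R,5S,6R)-2-[(2E,4E)-5-cyclohexylpenta-2,4-dienoylamino]-5,6-epoxy-4-[(E)-3-hydroxyprop-1-en-1-yl]-4-(triethylsilyloxy)cyclohex-2-en-1-one
Conditions: PPTS (0.2 equiv), MeOH–CH2Cl2, 0 °C
Reagents that add atoms: none
Why: Mild acid-catalysed methanolysis of silyl ethers is governed by steric access, so the primary allylic TES ether is cleaved well before the tertiary one.

Step 13
Reactants: 23 allylic alcohol
Product: 24 (4R,5S,6R)-2-[(2E,4E)-5-cyclohexylpenta-2,4-dienoylamino]-5,6-epoxy-4-[(E)-3-oxoprop-1-en-1-yl]-4-(triethylsilyloxy)cyclohex-2-en-1-one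
Conditions: MnO2 (excess), CH2Cl2, rt
Reagents that add atoms: none
Why: Heterogeneous, neutral MnO2 oxidation is selective for the allylic alcohol and stops at the E-enal.

Step 14
Reactants: 25 cyclopentane-1,3-dione
Product: 26 2-nitrocyclopentane-1,3-dione
Conditions: fuming HNO3, Et2O, 0 °C
Reagents that add atoms: nitric acid, O[N+](=O)[O-]
Why: Electrophilic nitration of the enol of a cyclic 1,3-dione occurs at the only nucleophilic carbon, C2.

Step 15
Reactants: 26 2-nitrocyclopentane-1,3-dione
Product: 27 2-amino-3-hydroxycyclopent-2-en-1-one hydrochloride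
Conditions: H2 (1 atm), 10% Pd/C, HCl, MeOH, rt
Reagents that add atoms: hydrogen chloride, Cl
Why: Catalytic hydrogenation of the nitro group in acid gives the amine as its salt, which prevents self-condensation of the aminodione.

Step 16
Reactants: 11 triethyl 4-phosphonocrotonate
Product: 28 (E)-4-(diethoxyphosphoryl)but-2-enoic acid
Conditions: LiOH·H2O (1.05 equiv), THF–H2O, 0 °C; aq. HCl
Reagents that add atoms: lithium hydroxide, [Li+].[OH-]
Why: Saponification is chemoselective because the carboxylic ester is far more electrophilic toward hydroxide than the phosphonate diester.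

Step 17
Reactants: 27 2-amino-3-hydroxycyclopent-2-en-1-one hydrochloride; 28 (E)-4-(diethoxyphosphoryl)but-2-enoic acid
Product: 30 diethyl [(E)-4-[(2-hydroxy-5-oxocyclopent-1-en-1-yl)amino]-4-oxobut-2-en-1-yl]phosphonate, via benzotriazolyl ester 29 (not isolated)
Conditions: EDC·HCl, HOBt, i-Pr2NEt, DMF, 0 °C → rt
Reagents that add atoms: none
Why: Carbodiimide/HOBt amide coupling acylates the liberated amine, and any O-acylation of the enol is corrected by O→N acyl shift to the more stable amide.

Step 18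
Reactants: 24 enal; 30 diethyl [(E)-4-[(2-hydroxy-5-oxocyclopent-1-en-1-yl)amino]-4-oxobut-2-en-1-yl]phosphonate
Product: 32 (4R,5S,6R)-2-[(2E,4E)-5-cyclohexylpenta-2,4-dienoylamino]-5,6-epoxy-4-[(1E,3E,5E)-7-[(2-hydroxy-5-oxocyclopent-1-en-1-yl)amino]-7-oxohepta-1,3,5-trien-1-yl]-4-(triethylsilyloxy)cyclohex-2-en-1-one, via dilithio phosphonate 31 (not isolated)
Conditions: 30 (2 equiv), LiHMDS (4.1 equiv), THF, −78 °C; 24, −78 → −30 °C; AcOH quench, dark
Reagents that add atoms: none
Why: In this vinylogous Horner–Wadsworth–Emmons reaction the first equivalent of base is absorbed by the acidic enol and the second gives the allylic phosphonate carbanion, which attacks the aldehyde (the most electrophilic site of 24) through C10 and eliminates phosphate to the E-alkene C9=C10, surplus reagent covering the enamide N–H and the TES ether preventing alkoxide formation at C4.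

Step 19
Reactants: 32 4-O-TES ether of the target
Product: 33 target CNP0111189.1, (4R,5S,6R)-2-[(2E,4E)-5-cyclohexylpenta-2,4-dienoylamino]-5,6-epoxy-4-hydroxy-4-[(1E,3E,5E)-7-[(2-hydroxy-5-oxocyclopent-1-en-1-yl)amino]-7-oxohepta-1,3,5-trien-1-yl]cyclohex-2-en-1-one
Conditions: HF·pyridine, pyridine, THF, 0 °C → rt, dark
Reagents that add atoms: none
Why: Buffered fluoride desilylation removes the tertiary TES ether, while the acceptor-flanked carbinol resists ionisation and the α-keto oxirane resists opening under these mild conditions.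

Compound list
1 | prop-2-yn-1-ol | C#CCO | starting material
2 | (E)-3-(tributylstannyl)prop-2-en-1-ol | CCCC[Sn](CCCC)(CCCC)/C=C/CO | intermediate
3 | 4,4-dimethoxycyclohexa-2,5-dien-1-one | COC1(OC)C=CC(=O)C=C1 | starting material
4 | lithium (E)-3-lithioprop-2-en-1-olate (dilithio reagent) | [Li]/C=C/CO[Li] | intermediate
5 | 1-[(E)-3-hydroxyprop-1-en-1-yl]-4,4-dimethoxycyclohexa-2,5-dien-1-ol | COC1(OC)C=CC(O)(/C=C/CO)C=C1 | intermediate
6 | 4-hydroxy-4-[(E)-3-hydroxyprop-1-en-1-yl]cyclohexa-2,5-dien-1-one | O=C1C=CC(O)(/C=C/CO)C=C1 | intermediate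
7 | 4-(triethylsilyloxy)-4-[(E)-3-(triethylsilyloxy)prop-1-en-1-yl]cyclohexa-2,5-dien-1-one | O=C1C=CC(O[Si](CC)(CC)CC)(/C=C/CO[Si](CC)(CC)CC)C=C1 | intermediate
8 | (S)-4-(triethylsilyloxy)-4-[(E)-3-(triethylsilyloxy)prop-1-en-1-yl]cyclohex-2-en-1-one | O=C1CC[C@](O[Si](CC)(CC)CC)(/C=C/CO[Si](CC)(CC)CC)C=C1 | intermediate
9 | (4S)-silyl dienol ether, 1-OTBS, 4-OTES, 4-[(E)-3-(TESO)prop-1-enyl]cyclohexa-1,5-diene | CC(C)(C)[Si](C)(C)OC1=CC[C@](O[Si](CC)(CC)CC)(/C=C/CO[Si](CC)(CC)CC)C=C1 | intermediate
10 | cyclohexanecarboxaldehyde | O=CC1CCCCC1 | starting material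
11 | triethyl 4-phosphonocrotonate | CCOC(=O)/C=C/CP(=O)(OCC)OCC | starting material
12 | lithiated triethyl 4-phosphonocrotonate | [Li+].CCOC(=O)/C=C/[CH-]P(=O)(OCC)OCC | intermediate
13 | ethyl (2E,4E)-5-cyclohexylpenta-2,4-dienoate | CCOC(=O)/C=C/C=C/C1CCCCC1 | intermediate
14 | (2E,4E)-5-cyclohexyl-N-hydroxypenta-2,4-dienamide | O=C(NO)/C=C/C=C/C1CCCCC1 | intermediate
15 | (2E,4E)-5-cyclohexylpenta-2,4-dienoyl nitroso compound | O=NC(=O)/C=C/C=C/C1CCCCC1 | intermediate
16 | (1S,4S,7S)-2-oxa-3-azabicyclo[2.2.2]oct-5-ene adduct (N on C2, O on C5, both syn to the C4 oxygen) | O=C(/C=C/C=C/C1CCCCC1)N1O[C@H]2C=C(O[Si](C)(C)C(C)(C)C)[C@@H]1C[C@]2(O[Si](CC)(CC)CC)/C=C/CO[Si](CC)(CC)CC | intermediate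
17 | (2S,4S,5S)-amido alcohol with C1=C6 TBS enol ether | O=C(/C=C/C=C/C1CCCCC1)N[C@H]1C[C@](O[Si](CC)(CC)CC)(/C=C/CO[Si](CC)(CC)CC)[C@@H](O)C=C1O[Si](C)(C)C(C)(C)C | intermediate
18 | (2S,4S,5R,6S)-6-bromo-5-hydroxy ketone (Br trans to the C5 hydroxyl) | O=C(/C=C/C=C/C1CCCCC1)N[C@H]1C[C@](O[Si](CC)(CC)CC)(/C=C/CO[Si](CC)(CC)CC)[C@@H](O)[C@H](Br)C1=O | intermediate
19 | (2S,4S,5S,6R)-5,6-epoxy-2-amido ketone | O=C(/C=C/C=C/C1CCCCC1)N[C@H]1C[C@](O[Si](CC)(CC)CC)(/C=C/CO[Si](CC)(CC)CC)[C@H]2O[C@H]2C1=O | intermediate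
20 | N-chloro amide of 19 | O=C(/C=C/C=C/C1CCCCC1)N(Cl)[C@H]1C[C@](O[Si](CC)(CC)CC)(/C=C/CO[Si](CC)(CC)CC)[C@H]2O[C@H]2C1=O | intermediate
21 | C2 N-acylimine | O=C(/C=C/C=C/C1CCCCC1)N=C1C[C@](O[Si](CC)(CC)CC)(/C=C/CO[Si](CC)(CC)CC)[C@H]2O[C@H]2C1=O | intermediate
22 | (4R,5S,6R)-bis-TES enamide | O=C(/C=C/C=C/C1CCCCC1)NC1=C[C@](O[Si](CC)(CC)CC)(/C=C/CO[Si](CC)(CC)CC)[C@H]2O[C@H]2C1=O | intermediate
23 | (4R,5S,6R)-C9 allylic alcohol, C4-OTES | O=C(/C=C/C=C/C1CCCCC1)NC1=C[C@](O[Si](CC)(CC)CC)(/C=C/CO)[C@H]2O[C@H]2C1=O | intermediate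
24 | (4R,5S,6R)-C9 enal, C4-OTES | O=C(/C=C/C=C/C1CCCCC1)NC1=C[C@](O[Si](CC)(CC)CC)(/C=C/C=O)[C@H]2O[C@H]2C1=O | intermediate
25 | cyclopentane-1,3-dione | O=C1CCC(=O)C1 | starting material
26 | 2-nitrocyclopentane-1,3-dione | O=C1CCC(=O)C1[N+](=O)[O-] | intermediate
27 | 2-amino-3-hydroxycyclopent-2-en-1-one hydrochloride | NC1=C(O)CCC1=O.Cl | intermediate
28 | (E)-4-(diethoxyphosphoryl)but-2-enoic acid | CCOP(=O)(OCC)C/C=C/C(=O)O | intermediate
29 | benzotriazol-1-yl (E)-4-(diethoxyphosphoryl)but-2-enoate | CCOP(=O)(OCC)C/C=C/C(=O)On1nnc2ccccc12 | intermediate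
30 | diethyl [(E)-4-[(2-hydroxy-5-oxocyclopent-1-en-1-yl)amino]-4-oxobut-2-en-1-yl]phosphonate | CCOP(=O)(OCC)C/C=C/C(=O)NC1=C(O)CCC1=O | intermediate
31 | dilithio derivative of 30 (enolate and C10 carbanion) | [Li+].[Li+].CCOP(=O)(OCC)[CH-]/C=C/C(=O)NC1=C([O-])CCC1=O | intermediate
32 | 4-O-triethylsilyl ether of the target | O=C(/C=C/C=C/C1CCCCC1)NC1=C[C@](O[Si](CC)(CC)CC)(/C=C/C=C/C=C/C(=O)NC2=C(O)CCC2=O)[C@H]2O[C@H]2C1=O | intermediate
33 | target CNP0111189.1 (4R,5S,6R) | O=C(/C=C/C=C/C1CCCCC1)NC1=C[C@](O)(/C=C/C=C/C=C/C(=O)NC2=C(O)CCC2=O)[C@H]2O[C@H]2C1=O | target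

Total step count: 19. Longest linear sequence: 13 steps (steps 1–5, 8–13, 18, 19).

Steps most likely to fail

Step 8. Three things may go wrong:
- insufficient discrimination between the two diene faces at C4
- erosion of regiocontrol
- consumption of the acylnitroso species by dienoyl units before it meets the diene

The fallback sets out from 8 and comes back at 22. It introduces the C5/C6 oxygen and the C2 nitrogen in separate, known operations.
- HF·pyridine frees both hydroxyls of 8 to give the diol enone F1.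
- Weitz–Scheffer epoxidation (t-BuOOH, Triton B, THF, 0 °C), guided by the free C4 hydroxyl as is usual for γ-hydroxy enones, gives the syn-epoxy diol F2.
- TESOTf/2,6-lutidine gives the bis-TES epoxy ketone F3.
- The potassium enolate (KHMDS, −78 °C; C2 is the only enolisable methylene) is azidated with trisyl azide and quenched with AcOH to give the α-azido ketone F4.
- Et3N induces loss of dinitrogen and tautomerisation to the 2-amino enone F5.
- In parallel, ester 13 is saponified (LiOH) to the dienoic acid F6 and converted with oxalyl chloride into the dienoyl chloride F7.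
- F7 acylates F5 (pyridine, CH2Cl2) to give 22.

Step 4. The catalyst may select poorly between the enantiotopic enone units, because the two C4 substituents differ little in size. Over-reduction to the cyclohexanone is the other risk.

The fallback sets out from 2 (through its dilithio form 4) and comes back at 8. It desymmetrises the saturated ketone instead.
- 4 is added to commercial 1,4-dioxaspiro[4.5]decan-8-one to give the ketal diol F8.
- Aqueous acid gives the hydroxy ketone F9.
- TESOTf/2,6-lutidine gives the bis-TES ketone F10.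
- Enantioselective deprotonation follows, with the lithium amide of (R,R)-bis(1-phenylethyl)amine (antipode chosen by a test run), LiCl and TMSCl as in situ quench at −100 °C. This gives the (R)-trimethylsilyl enol ether F11.
- Saegusa–Ito oxidation (Pd(OAc)2, MeCN) gives 8.

Step 18. Three things may go wrong:
- proton transfer from the enamide N–H to the carbanion
- base-induced degradation of the epoxy-enone core
- poor solubility of the doubly charged reagent

The fallback sets out from 24 (with 28 and 27) and comes back at 32. It forms the amide bond last.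
- 28 is esterified (allyl bromide, K2CO3, DMF) to the allyl phosphonocrotonate F12.
- The monoanion of F12 (LiHMDS, 1 equiv, −78 °C) converts 24 into the allyl trienoate F13.
- Pd(PPh3)4/N-methylaniline gives the trienoic acid F14 under neutral conditions.
- EDC/HOBt coupling with 27 gives 32.

Further compounds
F1 | step 8 | (S)-4-hydroxy-4-[(E)-3-hydroxyprop-1-en-1-yl]cyclohex-2-en-1-one | O=C1CC[C@](O)(/C=C/CO)C=C1
F2 | step 8 | (4S,5S,6R)-5,6-epoxy-4-hydroxy-4-[(E)-3-hydroxyprop-1-en-1-yl]cyclohexan-1-one | O=C1CC[C@](O)(/C=C/CO)[C@H]2O[C@H]21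
F3 | step 8 | (4S,5S,6R)-5,6-epoxy-4-(triethylsilyloxy)-4-[(E)-3-(triethylsilyloxy)prop-1-en-1-yl]cyclohexan-1-one | O=C1CC[C@](O[Si](CC)(CC)CC)(/C=C/CO[Si](CC)(CC)CC)[C@H]2O[C@H]21
F4 | step 8 | (4S,5S,6R)-2-azido derivative of F3 (C2 undefined) | [N-]=[N+]=NC1C[C@](O[Si](CC)(CC)CC)(/C=C/CO[Si](CC)(CC)CC)[C@H]2O[C@H]2C1=O
F5 | step 8 | (4R,5S,6R)-2-amino-5,6-epoxy-4-(triethylsilyloxy)-4-[(E)-3-(triethylsilyloxy)prop-1-en-1-yl]cyclohex-2-en-1-one | NC1=C[C@](O[Si](CC)(CC)CC)(/C=C/CO[Si](CC)(CC)CC)[C@H]2O[C@H]2C1=O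
F6 | step 8 | (2E,4E)-5-cyclohexylpenta-2,4-dienoic acid | OC(=O)/C=C/C=C/C1CCCCC1
F7 | step 8 | (2E,4E)-5-cyclohexylpenta-2,4-dienoyl chloride | ClC(=O)/C=C/C=C/C1CCCCC1
F8 | step 4 | 8-[(E)-3-hydroxyprop-1-en-1-yl]-1,4-dioxaspiro[4.5]decan-8-ol | OC/C=C/C1(O)CCC2(CC1)OCCO2
F9 | step 4 | 4-hydroxy-4-[(E)-3-hydroxyprop-1-en-1-yl]cyclohexan-1-one | O=C1CCC(O)(/C=C/CO)CC1
F10 | step 4 | 4-(triethylsilyloxy)-4-[(E)-3-(triethylsilyloxy)prop-1-en-1-yl]cyclohexan-1-one | O=C1CCC(O[Si](CC)(CC)CC)(/C=C/CO[Si](CC)(CC)CC)CC1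
F11 | step 4 | (R)-trimethylsilyl enol ether of F10 (C1=C6) | C[Si](C)(C)OC1=CC[C@@](O[Si](CC)(CC)CC)(/C=C/CO[Si](CC)(CC)CC)CC1
F12 | step 18 | allyl (E)-4-(diethoxyphosphoryl)but-2-enoate | C=CCOC(=O)/C=C/CP(=O)(OCC)OCC
F13 | step 18 | allyl (2E,4E,6E)-trienoate of the C4-OTES core | O=C(/C=C/C=C/C1CCCCC1)NC1=C[C@](O[Si](CC)(CC)CC)(/C=C/C=C/C=C/C(=O)OCC=C)[C@H]2O[C@H]2C1=O
F14 | step 18 | (2E,4E,6E)-trienoic acid of the C4-OTES core | O=C(/C=C/C=C/C1CCCCC1)NC1=C[C@](O[Si](CC)(CC)CC)(/C=C/C=C/C=C/C(=O)O)[C@H]2O[C@H]2C1=O
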